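The partner's half-life of 5.37 min is short against the run of 2.5 d, and I ask where this flask comes to rest rather than how fast it gets there.

solid substrate 20 mM; partner 40.0 mM; time 2.5 d

    solid substrate ⇌ starting material, rate k1*(cs1 - [starting material]) while solid is left; crystals form when [starting material] > cs1 (cs1 = 12 mM, k1 = 0.0200 /min)
    crystals ⇌ product, rate k2*(cs2 - [product]) while solid is left; crystals form when [product] > cs2 (cs2 = 6.8 mM, k2 = 2.87 /min)
    starting material ⇌ open intermediate (K3 = 2.5, k3 = 0.0200 /min)
    open intermediate + second intermediate ⇌ product (K4 = 89 /M, k4 = 0.287 /M/min)
    partner → second intermediate (k5 = 0.129 /min)

- why nothing more happens at 2.5 d, or that something still does (for what has run out or reacted, a solid counts together with what of it has only dissolved) (all of the solid substrate has reacted / the partner has run out first / forward and back rates have come level / it is still moving)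
- part of the solid substrate that has turned into other species by 2.5 d (what has only dissolved does not count)
- the product standing at 2.5 d, as a percentage of the solid substrate charged
- the open intermediate standing at 2.5 d, as a percentage of the solid substrate charged
- the starting material standing at 2.5 d, as a percentage of the solid substrate charged

- what is said of product includes crystals
- crystals, solid substrate is a solid; its amount is given per volume of the solution
- at the start none of the solid substrate is in solution
- what has only dissolved of solid substrate counts as not reacted
- the reaction counts as stopped when no species that holds the solid substrate changes by six tenths of a point or more over the second half of the time
- starting material means what is dissolved; the solid is not counted in it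
- run time (flask): 2.5 d

I count in fractions of the solid substrate charged: i for open intermediate, j for second intermediate. At its full dissolving rate the solid needs 1.39 h, which is short against the run. Open intermediate, taken up in a pseudo-first-order way by second intermediate at its lowest reckoned level, has a half-life of 2.01 h, also short against the run. Starting material and open intermediate relax towards each other with a half-life of 0.413 h, short against the run as well. So I treat the reversible steps as balanced by the end of this flask.

While crystals stand, dissolved product sits at its solubility, and the balance of open intermediate with second intermediate then asks:

i × j = 0.191

I call this the crystal product: the value that i times j takes once that balance holds with crystals standing, a kind of solubility product for the pair, reckoned as solubility over equilibrium constant over the square of the charge.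

Two extreme flasks can be solved at once. With the partner turned into second intermediate, if none of the charge took any of it up, j would be 2.00 and the crystal product would ask for i = 9.55%. If the whole charge took it up, j would be 1.00 and the crystal product would ask for i = 19.1%. What is taken up lies between none and the whole charge, so i lies between these two.

Starting material is i/K3, so what is not product is 1.40 × i, and that much second intermediate is spared. I go round from the upper extreme:

i = 19.1% gives j = 1.27, so i = 15.1%

i = 15.1% gives j = 1.21, so i = 15.8%

That leaves 6.31% starting material and 77.9% product. This product is more than the 34.0% that solution holds, so crystals do stand. Conversion comes to 93.7%. Solid substrate, counted with what of it has only dissolved, stays at 6.31%, above a fiftieth of its charge, while the partner reacts one way with the short half-life above, so I name the partner as the charge that runs out.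

The forecast says that forward and back rates have come level, with 93.7% converted, 78% product, 15.7% open intermediate and 6.3% starting material, “with the solid gone and partner left over”. Its amounts stand close to mine; on the ending we part.

The simulation says that the partner has run out first, with 93.7% converted, 78.1% product, 15.7% open intermediate and 6.27% starting material; the partner stands at 0% of its charge, second intermediate at 24.4 mM. The forward half-life of open intermediate into product, 0.084 d at 0.00374 d, is short against 2.5 d, and in this flask i times j reads 0.191 at 2.50 d, against the crystal product of 0.191. In the neighbour with 16 mM of partner, crystals stand at 3.33% and second intermediate at 8.53 mM; dividing 0.191 by its j of 0.427 gives 44.8%, and that neighbour holds 44.8% open intermediate.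

The numbers of this flask were set for the occasion; the result is computed.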